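Atom labels used throughout: the ring is O1–O2–C3–C4–C5–C6 as in the target, and the octenyl chain on C6 is C1'–C8' (ethyl branch on C4', alkene C5'=C6').

## Analysis of the target

The target is methyl 2-[(3S,4S,6S)-4,6-diethyl-6-[(4R,5E)-4-ethyloct-5-en-1-yl]-1,2-dioxan-3-yl]acetate, a monocyclic 1,2-dioxane of the plakortin type. C3 is a methine that carries the CH2CO2Me arm, C4 carries an ethyl group, and C6 is a quaternary peroxide carbon with an ethyl group and a ten-carbon chain. The chain holds an allylic stereocentre (C4') and an E-alkene (C5'=C6').

On the ring, the C3 arm, the C4 ethyl and the C6 ethyl are all cis and the long chain is trans to them. In the chair that keeps the C4 ethyl equatorial the C3 arm is axial, so the required 3,4-cis isomer is the less stable C3 epimer.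

The feature that decides the strategy is the O1–O2 bridge between C6 and C3. C6 carries an ethyl and a CH2CH2CH2R group that are sterically and conformationally equivalent. No diastereoselective or thermodynamic process can therefore tell its two faces apart. Its configuration has to be written into a peroxide-free precursor by a reagent-controlled step and then transferred stereospecifically. C4' is too remote to relay anything and must be set on its own.

The sensitive groups are:
- the O–O bond, which is attacked by low-valent metals, phosphines, hydrides, organometallics and heat;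
- the β-peroxy ester, where base causes retro-oxa-Michael cleavage or Kornblum–DeLaMare fragmentation at C3–H;
- the disubstituted alkene, which rules out late hydrogenation, diimide reduction or ozonolysis.

The synthesis is hard because three demands meet: a tertiary peroxide stereocentre with two near-identical alkyl groups, a contra-thermodynamic C3 centre, and a peroxide that must arrive late and under non-reducing, non-basic conditions.

## Retrosynthetic reasoning

**C3–CH2 bond (29 to 26 and 27).** The exocyclic C–C bond at C3 is cut, not the C3–O2 bond. Closing C3–O2 by conjugate addition would follow the ring's preference for an equatorial arm. C–C bond formation on the cyclic peroxycarbenium ion 28 is instead kinetically controlled and axial. The ester then arrives in the last step and never meets base. Both anomers of the peroxyacetal 26 serve, because they converge on 28. The forward reaction has to ionise 26 and add the silyl ketene acetal 27 cis to the C4 ethyl.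

**C–O bond of the C6 ethyl group (26 to 25).** The C6 ethyl is traced back to a 2-hydroxyethyl group. This extra oxygen is the price of the next disconnection: it is the ring oxygen of an oxetane. The forward reaction is a deoxygenation of a primary alcohol that leaves the O–O bond alone.

**O1–C6 and O2–C3 (25 to 22 and 23), the key disconnection.** Both C–O bonds of the peroxide bridge are cut at once. This returns hydrogen peroxide 23 and a carbon skeleton 22 that contains no peroxide. In 22, C6 is the quaternary carbon of a 2,2-dialkyloxetane and C3 is a dimethyl acetal. The cut is made here because tying the third substituent of C6 back as a four-membered ring makes C6 a defined stereocentre that an SN2 opening transfers with inversion. The gain is that the ring, the O–O bond and the quaternary stereocentre all form in one operation, and every earlier step may use organometallics, hydrides and palladium. The forward reaction has to open the oxetane at its tertiary carbon with inversion and close the hydroperoxide 24 onto the acetal carbon.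

**Oxetane back to the allylic alcohol (22 to 20 to 19 to 18).** The primary C–O bond of the oxetane is cut (Williamson closure of 1,3-diol 20). The diol is the hydride-opening product of 2,3-epoxy alcohol 19, which comes from Sharpless asymmetric epoxidation of the 3,3-dialkyl allylic alcohol 18. This turns the "ethyl versus chain" problem at C6 into a question of alkene geometry (which arm is cis to CH2OH), and that can be controlled.

**C5–C6 bond (18 and 17 to 10 and 15).** The trisubstituted alkene of 17 is cut at its only sp2–sp3 bond to the ring half. The geometry is stored in the (Z)-enol triflate 10 and copied by a stereoretentive Negishi coupling with the alkylzinc 16 made from iodide 15. This joins the two stereocentre-bearing halves convergently.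

**C1'–C2' bond (10 and 9 to 7 and 8).** The β-keto ester 9 is cut at the γ-carbon: alkylation of the dianion of methyl acetoacetate 8 with iodide 7. Compound 8 supplies C6, C1' and the two carbons that end as the C6 ethyl.

**C3'–C4' bond (7, 6 and 5 to 3 and 4).** The chain stereocentre is cut by a Johnson–Claisen transform. The orthoester 4 and the allylic alcohol 3 give ester 5 with 1,3-chirality transfer and an E-alkene. Compound 3 is a pseudo-symmetric 1,3-diethylallyl alcohol, made from enal 1 and diethylzinc 2, so both alkene substituents of the target are already in place.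

**C4 stereocentre (15, 14 and 13 to 11 and 12).** The ring-half fragment is cut between C4 and C3. The acyl oxazolidinone 11 is alkylated with the orthoformate 12 under auxiliary control, so C4 and the masked C3 aldehyde arrive together.

## Alternatives that were turned down

**Alternative 1:** the textbook route. Both ring C–O bonds are made as hydroperoxide additions, with the O–O unit from O2. The forward key steps are a cobalt-catalysed Mukaiyama–Isayama hydroperoxysilylation of the trisubstituted alkene of triene ester A1, then intramolecular oxa-Michael addition of the tertiary hydroperoxide A2 onto its (E)-enoate. It was turned down for three reasons: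
- The C6 radical is planar and flanked by ethyl and a CH2CH2 chain, so both C6 epimers of A2 should form in equal amounts and would be very hard to separate.
- Hydrogen-atom transfer does not fully spare the chain alkene or the enoate.
- The oxa-Michael closure is governed by the chair and prefers the diequatorial 3,4-trans ring, or equilibrates by retro-Michael, while the target needs the axial arm.

The route is short, but two of three ring stereocentres would be uncontrolled.

**Alternative 2:** both C–O bonds are made at once by [4+2] cycloaddition of singlet oxygen to diene A3. This gives the 3,6-dihydro-1,2-dioxine A4, and diimide reduction of C4=C5 follows. It was turned down for three reasons: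
- The C6 terminus of A3 is fully substituted, so one alkyl group must sit inside the s-cis diene. Cycloaddition should then lose to ene reactions at the many allylic C–H bonds, including those of the chain alkene.
- Nothing controls which diene face reacts, so the ring would be racemic relative to C4'.
- The trisubstituted ring alkene of A4 is reduced by diimide more slowly than the disubstituted chain alkene.

**Alternative 3:** the C6–C1' and C3–CH2 bonds are both made by peroxycarbenium chemistry on a preformed ring. The γ-keto aldehyde A5 and hydrogen peroxide give the 3,6-dimethoxy-1,2-dioxane A6. A Lewis acid ionises the ketal first and allyltrimethylsilane adds axially, trans to the C4 ethyl, to give A7. A second ionisation at C3 installs the acetate arm. This is the shortest plan, with three components around the ring, and its facial preferences match the target. It was turned down because only π-nucleophiles are known to add to peroxycarbenium ions, so the C6 substituent can only arrive as an allyl group. Extending the allyl group of A7 by a saturated sp3–sp3 bond to C4' needs hydroboration and copper- or nickel-mediated alkyl coupling, with reducing metals and alkoxide bases next to the O–O bond. Any unsaturated linker fails too, because its reduction cannot be separated from that of C5'=C6'. The risk would sit in several late steps and not in one.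

Key step: step 15

Remark: anhydrous ethereal H2O2 is prepared from commercial aqueous H2O2 and is not counted as a step; compounds 11 and 27 and both enantiomers of the amino alcohol DAIB are taken as purchasable.

## Route

Step 1
Reactants: 1 (E)-pent-2-enal; 2 diethylzinc
Product: 3 (3R,4E)-hept-4-en-3-ol
Conditions: (+)-DAIB (5 mol%), toluene, 0 °C; then 1 M HCl
Reagents that add atoms: none
Why: Amino-alcohol-catalysed asymmetric 1,2-addition of a dialkylzinc to an enal; the (−)-ligand is known to give (S)-carbinols from aryl and alkenyl aldehydes, so the (+)-ligand should give the (R)-alcohol, a pseudo-symmetric 1,3-diethylallyl alcohol.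

Step 2
Reactants: 3 (3R,4E)-hept-4-en-3-ol; 4 triethyl orthoacetate
Product: 5 ethyl (3R,4E)-3-ethylhept-4-enoate
Conditions: EtCO2H (cat.), neat 4 (6 equiv), 138 °C, EtOH distilled off
Reagents that add atoms: none
Why: Johnson–Claisen rearrangement through a chair transition state with the carbinol ethyl group equatorial; the C–O bond broken and the C–C bond formed lie on the same face of the allyl unit, so the (R)-carbinol should be transferred to the (R)-configured C4' with an E-alkene.

Step 3
Reactants: 5 ethyl (3R,4E)-3-ethylhept-4-enoate
Product: 6 (3R,4E)-3-ethylhept-4-en-1-ol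
Conditions: LiAlH4, Et2O, 0 °C; Fieser work-up
Reagents that add atoms: none
Why: Hydride reduction of an ester to the primary alcohol; the isolated alkene and the non-enolisable stereocentre are not affected.

Step 4
Reactants: 6 (3R,4E)-3-ethylhept-4-en-1-ol
Product: 7 (3E,5R)-5-ethyl-7-iodohept-3-ene
Conditions: I2, PPh3, imidazole, CH2Cl2, 0 °C to rt
Reagents that add atoms: iodine, II
Why: Appel-type iodination of an unhindered primary alcohol by SN2 displacement of the alkoxyphosphonium ion; no stereocentre is involved.

Step 5
Reactants: 8 methyl 3-oxobutanoate (methyl acetoacetate); 7 (3E,5R)-5-ethyl-7-iodohept-3-ene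
Product: 9 methyl (7R,8E)-7-ethyl-3-oxoundec-8-enoate
Conditions: NaH, THF, 0 °C; n-BuLi, 0 °C; then 7, 0 °C to rt; aq. NH4Cl
Reagents that add atoms: none
Why: γ-Alkylation of the acetoacetate dianion by a primary iodide; the more basic terminal carbanion reacts, which forms the C1'–C2' bond and delivers the β-keto ester whose ketone carbon becomes C6.

Step 6
Reactants: 9 methyl (7R,8E)-7-ethyl-3-oxoundec-8-enoate
Product: 10 methyl (2Z,7R,8E)-7-ethyl-3-{[(trifluoromethyl)sulfonyl]oxy}undeca-2,8-dienoate
Conditions: Tf2O, sat. aq. LiOH, toluene, 5 °C
Reagents that add atoms: trifluoromethanesulfonic anhydride, O=S(=O)(OS(=O)(=O)C(F)(F)F)C(F)(F)F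
Why: Stereoselective O-triflation of a β-keto ester under biphasic lithium hydroxide conditions; lithium chelation between the enolate oxygen and the ester carbonyl holds the (Z)-enolate, so OTf should end cis to the ester.

Step 7
Reactants: 11 (4S)-4-benzyl-3-butanoyl-1,3-oxazolidin-2-one; 12 trimethyl orthoformate
Product: 13 (4S)-4-benzyl-3-[(2R)-2-(dimethoxymethyl)butanoyl]-1,3-oxazolidin-2-one
Conditions: TiCl4, i-Pr2NEt, CH2Cl2, 0 °C; then 12, 0 °C
Reagents that add atoms: none
Why: Auxiliary-controlled alkylation of the chelated (Z)-titanium enolate by the dimethoxycarbenium ion from the orthoformate; the electrophile enters opposite the benzyl group, which sets the future C4 and brings in C3 as a dimethyl acetal.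

Step 8
Reactants: 13 (4S)-4-benzyl-3-[(2R)-2-(dimethoxymethyl)butanoyl]-1,3-oxazolidin-2-one
Product: 14 (2S)-2-(dimethoxymethyl)butan-1-ol
Conditions: LiBH4, MeOH (1 equiv), Et2O, 0 °C
Reagents that add atoms: none
Why: Reductive cleavage of the imide to the primary alcohol with return of the auxiliary; the acetal is inert to borohydride and the stereocentre is no longer enolisable once reduced.

Step 9
Reactants: 14 (2S)-2-(dimethoxymethyl)butan-1-ol
Product: 15 (2R)-2-(iodomethyl)-1,1-dimethoxybutane
Conditions: I2, PPh3, imidazole, CH2Cl2, 0 °C to rt
Reagents that add atoms: iodine, II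
Why: Appel-type iodination of the primary alcohol, buffered by imidazole so that the acetal survives; the stereocentre is a spectator (the descriptor changes only through the priority rules).

Step 10
Reactants: 15 (2R)-2-(iodomethyl)-1,1-dimethoxybutane; 10 methyl (2Z,7R,8E)-7-ethyl-3-{[(trifluoromethyl)sulfonyl]oxy}undeca-2,8-dienoate
Product: 17 methyl (2Z,7R,8E)-3-[(2S)-2-(dimethoxymethyl)butyl]-7-ethylundeca-2,8-dienoate, via alkylzinc iodide 16 (not isolated)
Conditions: Zn dust, LiCl, THF, 40 °C; then 10, PdCl2(dppf) (5 mol%), THF, 50 °C
Reagents that add atoms: none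
Why: Zinc insertion into the primary iodide and Negishi coupling with the enol triflate; oxidative addition and reductive elimination at the vinyl carbon go with retention, so the Z geometry of 10 is copied into 17 and fixes which alkyl arm is cis to the ester.

Step 11
Reactants: 17 methyl (2Z,7R,8E)-3-[(2S)-2-(dimethoxymethyl)butyl]-7-ethylundeca-2,8-dienoate
Product: 18 (2Z,7R,8E)-3-[(2S)-2-(dimethoxymethyl)butyl]-7-ethylundeca-2,8-dien-1-ol
Conditions: DIBAL-H (2.5 equiv), CH2Cl2, −78 °C; Rochelle salt
Reagents that add atoms: none
Why: 1,2-Reduction of the conjugated ester to the allylic alcohol without touching the alkene geometry or the acetal.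

Step 12
Reactants: 18 (2Z,7R,8E)-3-[(2S)-2-(dimethoxymethyl)butyl]-7-ethylundeca-2,8-dien-1-ol
Product: 19 [(2S,3R)-3-[(2S)-2-(dimethoxymethyl)butyl]-3-[(4R,5E)-4-ethyloct-5-en-1-yl]oxiran-2-yl]methanol
Conditions: Ti(Oi-Pr)4 (10 mol%), L-(+)-diethyl tartrate (12 mol%), t-BuOOH (anhydrous, 2 equiv), 4 Å MS, CH2Cl2, −20 °C
Reagents that add atoms: tert-butyl hydroperoxide, CC(C)(C)OO
Why: Sharpless asymmetric epoxidation under reagent control; L-(+)-tartrate gives the (2S,3R)-epoxide from a 3,3-dialkyl (Z)-allylic alcohol (the nerol pattern), so alkene geometry plus tartrate chirality define the future C6, and the chain alkene stays because it has no directing hydroxyl.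

Step 13
Reactants: 19 [(2S,3R)-3-[(2S)-2-(dimethoxymethyl)butyl]-3-[(4R,5E)-4-ethyloct-5-en-1-yl]oxiran-2-yl]methanol
Product: 20 (3R,7R,8E)-3-[(2S)-2-(dimethoxymethyl)butyl]-7-ethylundec-8-ene-1,3-diol
Conditions: Red-Al, THF, 0 °C to rt
Reagents that add atoms: none
Why: Hydroxyl-directed hydride delivery opens the 2,3-epoxy alcohol at C2 to give the 1,3-diol; the tertiary C–O bond is not broken, so the configuration of the future C6 is retained.

Step 14
Reactants: 20 (3R,7R,8E)-3-[(2S)-2-(dimethoxymethyl)butyl]-7-ethylundec-8-ene-1,3-diol
Product: 22 (2R)-2-[(2S)-2-(dimethoxymethyl)butyl]-2-[(4R,5E)-4-ethyloct-5-en-1-yl]oxetane, via primary monotosylate 21 (not isolated)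
Conditions: n-BuLi (1.0 equiv), THF, 0 °C; TsCl (1.0 equiv), 0 °C; n-BuLi (1.1 equiv), 0 to 60 °C
Reagents that add atoms: none
Why: Selective sulfonylation of the primary alkoxide and 4-exo-tet Williamson closure by the tertiary alkoxide; the stereocentre carries the nucleophilic oxygen and is retained.

Step 15
Reactants: 22 (2R)-2-[(2S)-2-(dimethoxymethyl)butyl]-2-[(4R,5E)-4-ethyloct-5-en-1-yl]oxetane; 23 hydrogen peroxide
Product: 25 2-[(3S,5S)-5-ethyl-3-[(4R,5E)-4-ethyloct-5-en-1-yl]-6-methoxy-1,2-dioxan-3-yl]ethan-1-ol, via tertiary hydroperoxide 24 (not isolated)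
Conditions: 23 (anhydrous, ca. 2 M in Et2O, 10 equiv), TMSOTf (0.3 equiv), Et2O, −78 to −20 °C; aq. NaHCO3; then PPTS (cat.), 4 Å MS, CH2Cl2, rt
Reagents that add atoms: none
Why: TMSOTf activates the oxetane oxygen and H2O2 attacks the tertiary carbon from the rear in a borderline SN2 opening, giving hydroperoxide 24 with inversion; this is the known Lewis-acid perhydrolysis of 2,2-dialkyloxetanes to 3-hydroperoxyalkanols. The acid then ionises the dimethyl acetal and the hydroperoxide adds to the oxocarbenium carbon, the known cyclisation of hydroperoxy acetals to 3-alkoxy-1,2-dioxanes. The 1,2-dioxane is closed in a 6-exo-trig mode by O2–C3 bond formation, after O1–C6 has formed in the intermolecular opening; if acetal exchange comes first, the ring closes by 6-exo-tet opening of the oxetane and the product and the inversion are the same. The new C6 stereocentre (ring position 3 in the name of 25) is controlled only by the oxetane configuration, which alkene geometry and the tartrate fixed earlier. The acetal carbon C3 forms as both anomers, which is intended because step 17 erases it. Attack at the tertiary and not the primary oxetane carbon is secured by the greater ability of the tertiary centre to bear positive charge under Lewis acid. Stereospecific substitution in place of ionisation is secured by low temperature, ether solvent, a large excess of a strong α-effect nucleophile and ring strain. The chain alkene is safe because no peracid or metal oxidant is present, and closure by the primary hydroxyl would need an eight-membered ring.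

Step 16
Reactants: 25 2-[(3S,5S)-5-ethyl-3-[(4R,5E)-4-ethyloct-5-en-1-yl]-6-methoxy-1,2-dioxan-3-yl]ethan-1-ol
Product: 26 (3S,5S)-3,5-diethyl-3-[(4R,5E)-4-ethyloct-5-en-1-yl]-6-methoxy-1,2-dioxane
Conditions: PPh3 and DEAD premixed, THF, −30 °C; then 25; then 2-nitrobenzenesulfonylhydrazide, −30 to 23 °C
Reagents that add atoms: none
Why: Mitsunobu displacement of the unhindered primary alcohol by the sulfonylhydrazide, loss of sulfinic acid to the monoalkyl diazene and loss of N2 give the alkane in one operation (reductive deoxygenation); premixing phosphine and azodicarboxylate leaves no free phosphine for the O–O bond, and the neutral conditions suit the peroxyacetal.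

Step 17
Reactants: 26 (3S,5S)-3,5-diethyl-3-[(4R,5E)-4-ethyloct-5-en-1-yl]-6-methoxy-1,2-dioxane; 27 tert-butyl[(1-methoxyethenyl)oxy]dimethylsilane
Product: 29 methyl 2-[(3S,4S,6S)-4,6-diethyl-6-[(4R,5E)-4-ethyloct-5-en-1-yl]-1,2-dioxan-3-yl]acetate, via peroxycarbenium triflate 28 (not isolated)
Conditions: 27 (3 equiv), TMSOTf (0.3 equiv), CH2Cl2, −78 °C
Reagents that add atoms: none
Why: The Lewis acid ionises both anomers of the peroxyacetal to the single peroxycarbenium ion 28 (stereoconvergent), which the silyl ketene acetal traps in a Mukaiyama-type addition, as known for 3-alkoxy-1,2-dioxolanes and 3-alkoxy-1,2-dioxanes. In the half-chair of 28 the C4 ethyl is pseudo-equatorial and the nucleophile enters on the pseudo-axial trajectory anti to C4–H, which leads directly to a chair with the new CH2CO2Me axial and cis to the C4 ethyl (3S); the C–C bond forms irreversibly, so the less stable epimer should not equilibrate. Catalytic acid at −78 °C should leave the tertiary C6–O bond, the alkene and the new β-peroxy ester alone.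

## Compound list

1 | (E)-pent-2-enal | CC/C=C/C=O | starting material
2 | diethylzinc | CC[Zn]CC | starting material
3 | (3R,4E)-hept-4-en-3-ol | CC/C=C/[C@H](O)CC | intermediate
4 | triethyl orthoacetate | CC(OCC)(OCC)OCC | starting material
5 | ethyl (3R,4E)-3-ethylhept-4-enoate | CC/C=C/[C@H](CC)CC(=O)OCC | intermediate
6 | (3R,4E)-3-ethylhept-4-en-1-ol | CC/C=C/[C@H](CC)CCO | intermediate
7 | (3E,5R)-5-ethyl-7-iodohept-3-ene | CC/C=C/[C@H](CC)CCI | intermediate
8 | methyl 3-oxobutanoate | CC(=O)CC(=O)OC | starting material
9 | methyl (7R,8E)-7-ethyl-3-oxoundec-8-enoate | CC/C=C/[C@H](CC)CCCC(=O)CC(=O)OC | intermediate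
10 | methyl (2Z,7R,8E)-7-ethyl-3-{[(trifluoromethyl)sulfonyl]oxy}undeca-2,8-dienoate | CC/C=C/[C@H](CC)CCC/C(OS(=O)(=O)C(F)(F)F)=C/C(=O)OC | intermediate
11 | (4S)-4-benzyl-3-butanoyl-1,3-oxazolidin-2-one | CCCC(=O)N1[C@@H](Cc2ccccc2)COC1=O | starting material
12 | trimethyl orthoformate | COC(OC)OC | starting material
13 | (4S)-4-benzyl-3-[(2R)-2-(dimethoxymethyl)butanoyl]-1,3-oxazolidin-2-one | CC[C@H](C(OC)OC)C(=O)N1[C@@H](Cc2ccccc2)COC1=O | intermediate
14 | (2S)-2-(dimethoxymethyl)butan-1-ol | CC[C@H](C(OC)OC)CO | intermediate
15 | (2R)-2-(iodomethyl)-1,1-dimethoxybutane | CC[C@H](C(OC)OC)CI | intermediate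
16 | [(2R)-2-(dimethoxymethyl)butyl]zinc iodide | CC[C@H](C(OC)OC)C[Zn]I | intermediate (not isolated)
17 | methyl (2Z,7R,8E)-3-[(2S)-2-(dimethoxymethyl)butyl]-7-ethylundeca-2,8-dienoate | CC/C=C/[C@H](CC)CCC/C(C[C@H](CC)C(OC)OC)=C/C(=O)OC | intermediate
18 | (2Z,7R,8E)-3-[(2S)-2-(dimethoxymethyl)butyl]-7-ethylundeca-2,8-dien-1-ol | CC/C=C/[C@H](CC)CCC/C(C[C@H](CC)C(OC)OC)=C/CO | intermediate
19 | [(2S,3R)-3-[(2S)-2-(dimethoxymethyl)butyl]-3-[(4R,5E)-4-ethyloct-5-en-1-yl]oxiran-2-yl]methanol | OC[C@@H]1O[C@]1(CCC[C@@H](CC)/C=C/CC)C[C@H](CC)C(OC)OC | intermediate
20 | (3R,7R,8E)-3-[(2S)-2-(dimethoxymethyl)butyl]-7-ethylundec-8-ene-1,3-diol | OCC[C@@](O)(CCC[C@@H](CC)/C=C/CC)C[C@H](CC)C(OC)OC | intermediate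
21 | (3R,7R,8E)-3-[(2S)-2-(dimethoxymethyl)butyl]-7-ethyl-3-hydroxyundec-8-en-1-yl 4-methylbenzenesulfonate | Cc1ccc(cc1)S(=O)(=O)OCC[C@@](O)(CCC[C@@H](CC)/C=C/CC)C[C@H](CC)C(OC)OC | intermediate (not isolated)
22 | (2R)-2-[(2S)-2-(dimethoxymethyl)butyl]-2-[(4R,5E)-4-ethyloct-5-en-1-yl]oxetane | C1CO[C@]1(CCC[C@@H](CC)/C=C/CC)C[C@H](CC)C(OC)OC | intermediate
23 | hydrogen peroxide | OO | starting material
24 | (3S,7R,8E)-3-[(2S)-2-(dimethoxymethyl)butyl]-7-ethyl-3-hydroperoxyundec-8-en-1-ol | OCC[C@](OO)(CCC[C@@H](CC)/C=C/CC)C[C@H](CC)C(OC)OC | intermediate (not isolated)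
25 | 2-[(3S,5S)-5-ethyl-3-[(4R,5E)-4-ethyloct-5-en-1-yl]-6-methoxy-1,2-dioxan-3-yl]ethan-1-ol, both anomers at the methoxy carbon (ring positions 3, 5, 6 of this name are C6, C4, C3 of the target) | CC/C=C/[C@H](CC)CCC[C@@]1(CCO)C[C@H](CC)C(OC)OO1 | intermediate
26 | (3S,5S)-3,5-diethyl-3-[(4R,5E)-4-ethyloct-5-en-1-yl]-6-methoxy-1,2-dioxane, both anomers | CC/C=C/[C@H](CC)CCC[C@@]1(CC)C[C@H](CC)C(OC)OO1 | intermediate
27 | tert-butyl[(1-methoxyethenyl)oxy]dimethylsilane | C=C(OC)O[Si](C)(C)C(C)(C)C | starting material
28 | (4S,6S)-4,6-diethyl-6-[(4R,5E)-4-ethyloct-5-en-1-yl]-5,6-dihydro-4H-1,2-dioxin-2-ium trifluoromethanesulfonate (target numbering, C3=O2+) | CC/C=C/[C@H](CC)CCC[C@@]1(CC)C[C@H](CC)C=[O+]O1.[O-]S(=O)(=O)C(F)(F)F | intermediate (not isolated)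
29 | methyl 2-[(3S,4S,6S)-4,6-diethyl-6-[(4R,5E)-4-ethyloct-5-en-1-yl]-1,2-dioxan-3-yl]acetate (CNP0124952.2) | CC/C=C/[C@H](CC)CCC[C@@]1(CC)C[C@H](CC)[C@H](CC(=O)OC)OO1 | target

## Step count and risk

Total step count: 17. Longest linear sequence: 14 (steps 1–6 and 10–17); steps 7–9 form a three-step side branch that joins at step 10.

**Step 15 (key step).** The most likely failure is partial ionisation at the tertiary carbon, which leaks the substitution towards SN1 and erodes the inversion at C6. Acid-promoted Hock-type fragmentation of the tertiary hydroperoxide and premature exchange at the acetal are further risks. Because ethyl and chain are so alike, a C6 epimer would be very hard to remove. Fallback: the two C–O bonds are made in the reverse order. From 22, acetal exchange with ethereal H2O2 under a weak Brønsted acid (PPTS, conditions that should leave a 2,2-dialkyloxetane closed) should give the α-methoxy hydroperoxide F1. F1 is isolated and then cyclised with a catalytic Lewis acid (Yb(OTf)3 or TMSOTf, CH2Cl2, −40 °C) by intramolecular 6-exo-tet opening of the oxetane. This is a known, stereospecific alkylation of a hydroperoxide by a tethered oxetane, and it comes back to the route at 25.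

**Step 17.** The risk is poor facial selectivity in the capture of the peroxycarbenium ion, through the half-chair with an axial C4 ethyl or a twist pathway. Proton loss from C4 to a ring enol ether would also erode C4, and the acid could ionise the C6–O bond. Fallback: from 26, mild aqueous acid (TFA, THF/H2O) should give the lactol F2, which is in equilibrium with the open γ-hydroperoxy aldehyde. Wittig reaction with methyl (triphenylphosphoranylidene)acetate should give the (E)-enoate hydroperoxide F3. Amine-catalysed intramolecular oxa-Michael addition (Et2NH, CF3CH2OH) then closes the ring to 29 and its C3 epimer. These are diastereomers of different ring shape and are separated by chromatography. This is the textbook closure: known chemistry, paid for with C3 selectivity.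

**Step 16.** The risk is reduction of the O–O bond by free phosphine, and radical fragmentation of the peroxide while the diazene decomposes. Fallback: from 25, iodination with preformed Ph3P·I2 and imidazole should give the iodide F4. Tin hydride reduction at high hydride concentration (n-Bu3SnH, Et3B/air, toluene, 0 °C) then gives 26. The primary radical is γ to the peroxide oxygen, and 4-exo attack on oxygen is slow against hydrogen transfer.

**Step 10.** The risk is slow transmetallation of the β-branched alkylzinc and loss of alkene geometry (palladium hydride or enoate isomerisation), which would reappear as loss of C6 configuration after steps 12–15. Fallback: from 9, the chelation-controlled (Z)-enol phosphate F5 is made (NaH, ClP(O)(OEt)2, Et2O, 0 °C). It is treated with the Gilman cuprate F6, prepared from iodide 15 (t-BuLi, −78 °C, then CuI). This is an addition–elimination with retention that returns to 17.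

## Further compounds

F1 | step 15 | (2R)-2-{(2S)-2-[hydroperoxy(methoxy)methyl]butyl}-2-[(4R,5E)-4-ethyloct-5-en-1-yl]oxetane | C1CO[C@]1(CCC[C@@H](CC)/C=C/CC)C[C@H](CC)C(OC)OO
F2 | step 17 | (4S,6S)-4,6-diethyl-6-[(4R,5E)-4-ethyloct-5-en-1-yl]-1,2-dioxan-3-ol | CC/C=C/[C@H](CC)CCC[C@@]1(CC)C[C@H](CC)C(O)OO1
F3 | step 17 | methyl (2E,4S,6S,10R,11E)-4,6,10-triethyl-6-hydroperoxytetradeca-2,11-dienoate | CC/C=C/[C@H](CC)CCC[C@](CC)(OO)C[C@H](CC)/C=C/C(=O)OC
F4 | step 16 | (3S,5S)-5-ethyl-3-[(4R,5E)-4-ethyloct-5-en-1-yl]-3-(2-iodoethyl)-6-methoxy-1,2-dioxane | CC/C=C/[C@H](CC)CCC[C@@]1(CCI)C[C@H](CC)C(OC)OO1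
F5 | step 10 | methyl (2Z,7R,8E)-3-[(diethoxyphosphoryl)oxy]-7-ethylundeca-2,8-dienoate | CC/C=C/[C@H](CC)CCC/C(OP(=O)(OCC)OCC)=C/C(=O)OC
F6 | step 10 | lithium bis[(2R)-2-(dimethoxymethyl)butyl]cuprate | [Li+].CC[C@H](C(OC)OC)C[Cu-]C[C@H](CC)C(OC)OC
A1 | alternative 1 | methyl (2E,4S,10R,11E)-4,10-diethyl-6-ethylidenetetradeca-2,11-dienoate | CC/C=C/[C@H](CC)CCCC(=CC)C[C@H](CC)/C=C/C(=O)OC
A2 | alternative 1 | methyl (2E,4S,10R,11E)-4,6,10-triethyl-6-hydroperoxytetradeca-2,11-dienoate, both C6 epimers | CC/C=C/[C@H](CC)CCCC(CC)(OO)C[C@H](CC)/C=C/C(=O)OC
A3 | alternative 2 | methyl (10R,11E)-4,6,10-triethyltetradeca-3,5,11-trienoate | CC/C=C/[C@H](CC)CCCC(CC)=CC(CC)=CCC(=O)OC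
A4 | alternative 2 | methyl 2-{4,6-diethyl-6-[(4R,5E)-4-ethyloct-5-en-1-yl]-3,6-dihydro-1,2-dioxin-3-yl}acetate, ring centres uncontrolled | CC/C=C/[C@H](CC)CCCC1(CC)C=C(CC)C(CC(=O)OC)OO1
A5 | alternative 3 | (2S)-2-ethyl-4-oxohexanal | CCC(=O)C[C@H](CC)C=O
A6 | alternative 3 | (4S)-4,6-diethyl-3,6-dimethoxy-1,2-dioxane | CC[C@H]1CC(CC)(OC)OOC1OC
A7 | alternative 3 | (4S,6S)-4,6-diethyl-3-methoxy-6-(prop-2-en-1-yl)-1,2-dioxane | C=CC[C@@]1(CC)C[C@H](CC)C(OC)OO1
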